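**Retrosynthetic overview**
1. The only bond to be made is the diaryl ether C–O bond. Every C–C bond lies inside a benzene ring that is bought intact, so no ring is formed in the route.
2. The cut is made at O–C6 of ring A (the methoxy ring), not at the usual O–ring B bond. The synthons are a 3,5-dibromo-2-methoxyphenyl cation and 2,4-dibromophenoxide.
3. C6 of 2,4-dibromoanisole (1) is itself a nucleophilic carbon, as is the phenol oxygen. Its polarity is reversed by direct C–H λ3-iodanation to the diaryliodonium triflate (2), an aryl-cation equivalent.
4. Salt 2 is captured by 2,4-dibromophenol (3) without a metal to give target 6. All four bromines and the OMe group come from the starting materials.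

Assumption: 6 has no stereocentre and no hindered axis, because the ether rotates freely. It is therefore achiral, and the drawn structure is the single species to be made.

**Step 1**
Reactants: 1 2,4-dibromoanisole (2,4-dibromo-1-methoxybenzene)
Product: 2 (3,5-dibromo-2-methoxyphenyl)(phenyl)iodonium trifluoromethanesulfonate
Conditions: PhI(OAc)2 (1.0 equiv), TfOH (2.0 equiv), CH2Cl2, 0 °C, 30 min; then 1 (1.1 equiv), 0 °C to rt, 16 h; evaporate, triturate with Et2O
Reagents that add atoms: (diacetoxyiodo)benzene CC(=O)OI(OC(C)=O)c1ccccc1; trifluoromethanesulfonic acid OS(=O)(=O)C(F)(F)F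
Why: This is an electrophilic aromatic substitution by trivalent iodine (diaryliodonium triflate synthesis), in which the PhI(OAc)2/TfOH reagent, strong enough to attack halobenzenes, should take the only methoxy-activated free position of 1 (C6, ortho to OMe, para position blocked by Br, summed σ+ close to that of the para carbon of bromobenzene) and so turn this nucleophilic carbon into an aryl-cation equivalent; no stereocentre is formed.

**Step 2**
Reactants: 2 (3,5-dibromo-2-methoxyphenyl)(phenyl)iodonium trifluoromethanesulfonate; 3 2,4-dibromophenol
Product: 6 1,5-dibromo-3-(2,4-dibromophenoxy)-2-methoxybenzene, via potassium 2,4-dibromophenoxide 4 (not isolated), via aryloxy(diaryl)-λ3-iodane 5 (not isolated)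
Conditions: 3 (1.0 equiv), KOt-Bu (1.0 equiv), THF, 0 °C, 15 min; then 2 (1.1 equiv), 40 °C, 6 h
Reagents that add atoms: potassium tert-butoxide CC(C)(C)[O-].[K+] (its potassium appears in 4 only; 6 holds no reagent atom)
Why: This is a metal-free O-arylation by ligand exchange and ligand coupling at trivalent iodine, in which phenoxide 4 displaces triflate to give T-shaped 5, the oxygen then couples with the ipso carbon of the more electron-poor ring A (two Br meta to the C–I carbon, Σσm about +0.8, outweighing the ortho OMe) rather than with phenyl, PhI leaves, and the four C–Br bonds survive because no transition metal is present; no stereocentre is formed.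

**Compound list**
1 | 2,4-dibromoanisole | COc1ccc(Br)cc1Br | starting material
2 | (3,5-dibromo-2-methoxyphenyl)(phenyl)iodonium trifluoromethanesulfonate | COc1c(Br)cc(Br)cc1[I+]c1ccccc1.[O-]S(=O)(=O)C(F)(F)F | intermediate
3 | 2,4-dibromophenol | Oc1ccc(Br)cc1Br | starting material
4 | potassium 2,4-dibromophenoxide (formed in the flask) | [K+].[O-]c1ccc(Br)cc1Br | intermediate
5 | (2,4-dibromophenoxy)(3,5-dibromo-2-methoxyphenyl)(phenyl)-λ3-iodane (formed in the flask) | COc1c(Br)cc(Br)cc1I(Oc1ccc(Br)cc1Br)c1ccccc1 | intermediate
6 | 1,5-dibromo-3-(2,4-dibromophenoxy)-2-methoxybenzene (achiral) | COc1c(Br)cc(Br)cc1Oc1ccc(Br)cc1Br | target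

**Total step count:** 2
**Longest linear sequence:** 2

**Steps most likely to fail** (the route has only two steps, so both are ranked)

Highest risk, step 1. C6 of 1 is only about as nucleophilic as bromobenzene, and its methoxy group is crowded by the neighbouring Br. The iodanation may therefore be slow, or ipso attack and bromine migration in TfOH may erode the regiochemistry.

The fallback sets out from 3 and comes back to the route at 2. The C–I bond is installed under phenol control, and the roles of the two arenes are exchanged.
- Compound 3 is iodinated at its only free ortho position (N-iodosuccinimide, cat. TsOH, MeCN, rt) to 2,4-dibromo-6-iodophenol F1.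
- O-methylation (MeI, K2CO3, acetone, reflux) gives 1,5-dibromo-3-iodo-2-methoxybenzene F2.
- Oxidation with mCPBA and TfOH in CH2Cl2 gives (3,5-dibromo-2-methoxyphenyl)(hydroxy)-λ3-iodanyl triflate F3, which is not isolated.
- F3 is now the electrophile. It attacks added benzene, an unhindered partner with no regiochemical question, and delivers 2.

Second risk, step 2. The ortho OMe group lowers the tendency of ring A to be transferred, so some phenyl transfer may compete. That would give 2,4-dibromophenyl phenyl ether. The hindered, weakly nucleophilic phenoxide may also react slowly.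

The fallback sets out from 3 and comes back to the route at 6. Ring A is brought in as a saturated enolonium equivalent and aromatised afterwards.
- Compound 3 is alkylated with 2-chlorocyclohexanone (K2CO3, cat. KI, acetone, reflux) to racemic 2-(2,4-dibromophenoxy)cyclohexan-1-one F4.
- Br2 (4.2 equiv, AcOH, rt to 70 °C) first dehydrogenates the ketone by two rounds of α-bromination and HBr loss. This gives 2-(2,4-dibromophenoxy)phenol F5, which is not isolated.
- The remaining Br2 brominates F5 ortho and para to the free OH, giving 2,4-dibromo-6-(2,4-dibromophenoxy)phenol F6.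
- MeI and K2CO3 in acetone then give 6.
- The stereocentre of F4 is erased on aromatisation.

**Further compounds**
F1 | step 1 | 2,4-dibromo-6-iodophenol | Oc1c(Br)cc(Br)cc1I
F2 | step 1 | 1,5-dibromo-3-iodo-2-methoxybenzene | COc1c(Br)cc(Br)cc1I
F3 | step 1 | (3,5-dibromo-2-methoxyphenyl)(hydroxy)-λ3-iodanyl triflate | COc1c(Br)cc(Br)cc1I(O)OS(=O)(=O)C(F)(F)F
F4 | step 2 | 2-(2,4-dibromophenoxy)cyclohexan-1-one (racemic) | O=C1CCCCC1Oc1ccc(Br)cc1Br
F5 | step 2 | 2-(2,4-dibromophenoxy)phenol | Oc1ccccc1Oc1ccc(Br)cc1Br
F6 | step 2 | 2,4-dibromo-6-(2,4-dibromophenoxy)phenol | Oc1c(Br)cc(Br)cc1Oc1ccc(Br)cc1Br
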